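**Retrosynthetic overview**
1. The target is released from its tribenzyl-protected keto ester by one neutral global hydrogenolysis (benzyl ester, aryl benzyl ether, alkyl benzyl ether).
2. Key C–C disconnection: the ArCH2–C(=O) bond, made by a crossed Claisen-type condensation of a laterally lithiated benzyl ortho-toluate (a vinylogous ester enolate) with a C12 Weinreb amide.
3. The toluate comes from orcinol: Vilsmeier formylation, selective 4-O-methylation, 2-O-benzylation, Pinnick oxidation, benzyl esterification.
4. The Weinreb amide comes from 12-hydroxydodecanoic acid: O-benzylation, then CDI amidation.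
5. No ring is formed; the benzene ring is carried intact from orcinol.

Assumption: the target has no stereocentre and is achiral, so the SMILES defines it completely and no stereocontrol is needed.

**Step 1**
Reactants: 1 orcinol (5-methylbenzene-1,3-diol)
Product: 3 2,4-dihydroxy-6-methylbenzaldehyde, via aryl iminium chloride 2 (not isolated)
Conditions: POCl3, DMF, 0 °C → rt; then H2O, 50 °C
Reagents that add atoms: N,N-dimethylformamide CN(C)C=O; water O
Why: Vilsmeier–Haack formylation, in which the chloroiminium ion attacks the ring position para to one OH and ortho to the other (not the hindered position between the two OH groups) and water hydrolyses iminium salt 2 to the aldehyde.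

**Step 2**
Reactants: 3 2,4-dihydroxy-6-methylbenzaldehyde
Product: 4 2-hydroxy-4-methoxy-6-methylbenzaldehyde
Conditions: MeI (1.05 equiv), K2CO3 (1.0 equiv), acetone, rt
Reagents that add atoms: iodomethane CI
Why: Williamson ether synthesis, selective because the 2-OH is tied up in a hydrogen bond to the formyl group, so one equivalent of MeI alkylates only the free, more acidic 4-OH.

**Step 3**
Reactants: 4 2-hydroxy-4-methoxy-6-methylbenzaldehyde
Product: 5 2-(benzyloxy)-4-methoxy-6-methylbenzaldehyde
Conditions: BnBr, K2CO3, DMF, 60 °C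
Reagents that add atoms: benzyl bromide BrCc1ccccc1
Why: Williamson ether synthesis under more forcing conditions benzylates the remaining hydrogen-bonded phenol, masking it as an ether that tolerates LiN(i-Pr)2 and is removed later by hydrogenolysis.

**Step 4**
Reactants: 5 2-(benzyloxy)-4-methoxy-6-methylbenzaldehyde
Product: 6 2-(benzyloxy)-4-methoxy-6-methylbenzoic acid
Conditions: NaClO2, NaH2PO4, 2-methyl-2-butene, t-BuOH/THF/H2O, 0 °C → rt
Reagents that add atoms: sodium chlorite NaClO2 [Na+].[O-]Cl=O
Why: Pinnick oxidation converts the hindered, electron-rich aldehyde to the acid without touching the benzyl ether, the alkene scavenger protecting the activated ring from chlorination.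

**Step 5**
Reactants: 6 2-(benzyloxy)-4-methoxy-6-methylbenzoic acid
Product: 7 benzyl 2-(benzyloxy)-4-methoxy-6-methylbenzoate
Conditions: BnBr, K2CO3, DMF, rt
Reagents that add atoms: benzyl bromide BrCc1ccccc1
Why: Esterification by SN2 O-alkylation of the carboxylate is insensitive to the two ortho substituents that block acyl substitution, and gives an ester cleavable under neutral hydrogenolysis.

**Step 6**
Reactants: 8 12-hydroxydodecanoic acid
Product: 10 12-(benzyloxy)dodecanoic acid, via benzyl 12-(benzyloxy)dodecanoate 9 (not isolated)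
Conditions: NaH (3 equiv), BnBr (2.5 equiv), n-Bu4NI (cat.), THF/DMF, 0 °C → rt; then NaOH, MeOH/H2O, 60 °C; aq. HCl
Reagents that add atoms: benzyl bromide BrCc1ccccc1; sodium hydroxide NaOH [Na+].[OH-]
Why: Williamson etherification of the alkoxide (the carboxylate is benzylated as well) followed by saponification of ester 9 returns the free acid while the benzyl ether stays.

**Step 7**
Reactants: 10 12-(benzyloxy)dodecanoic acid
Product: 12 12-(benzyloxy)-N-methoxy-N-methyldodecanamide, via acyl imidazolide 11 (not isolated)
Conditions: CDI, CH2Cl2, rt; then MeNHOMe·HCl, rt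
Reagents that add atoms: N,O-dimethylhydroxylamine hydrochloride CNOC.Cl
Why: Amide coupling through CDI activation to acyl imidazolide 11 and aminolysis gives the Weinreb amide cleanly, the released imidazole serving as the base for the amine hydrochloride.

**Step 8**
Reactants: 7 benzyl 2-(benzyloxy)-4-methoxy-6-methylbenzoate; 12 12-(benzyloxy)-N-methoxy-N-methyldodecanamide
Product: 15 benzyl 2-(benzyloxy)-6-[13-(benzyloxy)-2-oxotridecyl]-4-methoxybenzoate, via lithiated toluate 13 (not isolated), via lithium hemiaminal alkoxide 14 (not isolated)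
Conditions: LiN(i-Pr)2 (1.05 equiv to 7), THF, −78 °C, 20 min; then 12 (0.75 equiv), −78 °C, 1 h; aq. NH4Cl at −78 °C
Reagents that add atoms: none
Why: Lateral lithiation of the ortho-toluate gives a vinylogous ester enolate whose acylation by the Weinreb amide is a crossed Claisen-type condensation, and the chelated adduct 14 survives until the cold quench, which prevents over-addition and base-induced cyclisation onto the ester.

**Step 9**
Reactants: 15 benzyl 2-(benzyloxy)-6-[13-(benzyloxy)-2-oxotridecyl]-4-methoxybenzoate
Product: 16 2-hydroxy-6-(13-hydroxy-2-oxotridecyl)-4-methoxybenzoic acid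
Conditions: H2 (1 atm), 10% Pd/C, EtOAc, rt
Reagents that add atoms: none
Why: Catalytic hydrogenolysis cleaves the benzyl ester and both benzyl ethers under neutral conditions that leave the non-conjugated ketone and the aryl methyl ether intact and avoid the acid or base that would close the keto acid to an isocoumarin or a naphthalenediol.

**Compound list**
1 | orcinol (5-methylbenzene-1,3-diol) | Cc1cc(O)cc(O)c1 | starting material
2 | N-[(2,4-dihydroxy-6-methylphenyl)methylidene]-N-methylmethanaminium chloride | C[N+](C)=Cc1c(C)cc(O)cc1O.[Cl-] | intermediate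
3 | 2,4-dihydroxy-6-methylbenzaldehyde | Cc1cc(O)cc(O)c1C=O | intermediate
4 | 2-hydroxy-4-methoxy-6-methylbenzaldehyde | COc1cc(C)c(C=O)c(O)c1 | intermediate
5 | 2-(benzyloxy)-4-methoxy-6-methylbenzaldehyde | COc1cc(C)c(C=O)c(OCc2ccccc2)c1 | intermediate
6 | 2-(benzyloxy)-4-methoxy-6-methylbenzoic acid | COc1cc(C)c(C(=O)O)c(OCc2ccccc2)c1 | intermediate
7 | benzyl 2-(benzyloxy)-4-methoxy-6-methylbenzoate | COc1cc(C)c(C(=O)OCc2ccccc2)c(OCc2ccccc2)c1 | intermediate
8 | 12-hydroxydodecanoic acid | OCCCCCCCCCCCC(=O)O | starting material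
9 | benzyl 12-(benzyloxy)dodecanoate | O=C(CCCCCCCCCCCOCc1ccccc1)OCc1ccccc1 | intermediate
10 | 12-(benzyloxy)dodecanoic acid | OC(=O)CCCCCCCCCCCOCc1ccccc1 | intermediate
11 | 1-[12-(benzyloxy)dodecanoyl]-1H-imidazole | O=C(CCCCCCCCCCCOCc1ccccc1)n1ccnc1 | intermediate
12 | 12-(benzyloxy)-N-methoxy-N-methyldodecanamide | CON(C)C(=O)CCCCCCCCCCCOCc1ccccc1 | intermediate
13 | benzyl 2-(benzyloxy)-6-(lithiomethyl)-4-methoxybenzoate | [Li]Cc1cc(OC)cc(OCc2ccccc2)c1C(=O)OCc1ccccc1 | intermediate
14 | lithium 1-{3-(benzyloxy)-2-[(benzyloxy)carbonyl]-5-methoxyphenyl}-13-(benzyloxy)-2-[methoxy(methyl)amino]tridecan-2-olate | [Li]OC(Cc1cc(OC)cc(OCc2ccccc2)c1C(=O)OCc1ccccc1)(CCCCCCCCCCCOCc1ccccc1)N(C)OC | intermediate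
15 | benzyl 2-(benzyloxy)-6-[13-(benzyloxy)-2-oxotridecyl]-4-methoxybenzoate | COc1cc(CC(=O)CCCCCCCCCCCOCc2ccccc2)c(C(=O)OCc2ccccc2)c(OCc2ccccc2)c1 | intermediate
16 | 2-hydroxy-6-(13-hydroxy-2-oxotridecyl)-4-methoxybenzoic acid | COc1cc(O)c(C(=O)O)c(CC(=O)CCCCCCCCCCCO)c1 | target

**Total step count:** 9
**Longest linear sequence:** 7 (steps 1–5, 8, 9)

**Three steps most likely to fail**

Step 8 (Claisen-type condensation). The risks are attack of the benzylic anion on the benzyl ester of a second molecule, enolisation of the Weinreb amide, and cyclisation of the product enolate onto the ester if the mixture warms. The fallback sets out from acid 6 and comes back to the route at target 16. Acid 6 is deprotonated twice with 2.2 equiv LiN(i-Pr)2 (THF, −78 °C) to lithium 2-(benzyloxy)-6-(lithiomethyl)-4-methoxybenzoate F1, a carboxylate dianion that carries no electrophilic ester and so can neither self-condense nor lactonise. Addition of Weinreb amide 12 and work-up at pH 4 gives 2-(benzyloxy)-6-[13-(benzyloxy)-2-oxotridecyl]-4-methoxybenzoic acid F2. Hydrogenolysis of its two benzyl ethers (H2, 10% Pd/C, EtOAc) gives 16.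

Step 9 (global hydrogenolysis). The alkyl benzyl ether is the slowest of the three groups to cleave, and a long exposure risks reduction of the ketone and lactol or isocoumarin formation. The fallback sets out from 8 and comes back at 16, replacing the alkyl benzyl ether by a silyl ether that is removed before the hydrogenolysis. Acid 8 is coupled with MeNHOMe·HCl (EDC·HCl, HOBt, N-methylmorpholine, CH2Cl2) to 12-hydroxy-N-methoxy-N-methyldodecanamide F3. This is silylated (TBSCl, imidazole, DMF) to 12-[(tert-butyldimethylsilyl)oxy]-N-methoxy-N-methyldodecanamide F4. Condensation with lithiated toluate 13, generated from 7 as in step 8, gives benzyl 2-(benzyloxy)-6-{13-[(tert-butyldimethylsilyl)oxy]-2-oxotridecyl}-4-methoxybenzoate F5. HF·pyridine (THF, 0 °C) then gives benzyl 2-(benzyloxy)-6-(13-hydroxy-2-oxotridecyl)-4-methoxybenzoate F6. This needs only the fast hydrogenolysis of a benzyl ester and an aryl benzyl ether (H2, 10% Pd/C, EtOAc, short time) to reach 16.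

Step 2 (selective mono-methylation). The risk is over-methylation, or a mixture of mono-ethers that is hard to separate. The fallback sets out from 3 and comes back at 4. Aldehyde 3 is methylated exhaustively (excess MeI, K2CO3, acetone, reflux) to 2,4-dimethoxy-6-methylbenzaldehyde F7. BCl3 (CH2Cl2, −78 → 0 °C) then removes only the methyl ether ortho to the formyl group, through a six-membered boron chelate, and gives 4.

**Further compounds**
F1 | step 8 | lithium 2-(benzyloxy)-6-(lithiomethyl)-4-methoxybenzoate | [Li]Cc1cc(OC)cc(OCc2ccccc2)c1C(=O)O[Li]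
F2 | step 8 | 2-(benzyloxy)-6-[13-(benzyloxy)-2-oxotridecyl]-4-methoxybenzoic acid | COc1cc(CC(=O)CCCCCCCCCCCOCc2ccccc2)c(C(=O)O)c(OCc2ccccc2)c1
F3 | step 9 | 12-hydroxy-N-methoxy-N-methyldodecanamide | CON(C)C(=O)CCCCCCCCCCCO
F4 | step 9 | 12-[(tert-butyldimethylsilyl)oxy]-N-methoxy-N-methyldodecanamide | CON(C)C(=O)CCCCCCCCCCCO[Si](C)(C)C(C)(C)C
F5 | step 9 | benzyl 2-(benzyloxy)-6-{13-[(tert-butyldimethylsilyl)oxy]-2-oxotridecyl}-4-methoxybenzoate | COc1cc(CC(=O)CCCCCCCCCCCO[Si](C)(C)C(C)(C)C)c(C(=O)OCc2ccccc2)c(OCc2ccccc2)c1
F6 | step 9 | benzyl 2-(benzyloxy)-6-(13-hydroxy-2-oxotridecyl)-4-methoxybenzoate | COc1cc(CC(=O)CCCCCCCCCCCO)c(C(=O)OCc2ccccc2)c(OCc2ccccc2)c1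
F7 | step 2 | 2,4-dimethoxy-6-methylbenzaldehyde | COc1cc(C)c(C=O)c(OC)c1
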